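**Plan**

1. Numbering: C1 methyl-bearing fusion carbon, C2, C3, C4 isopropyl carbinol, C5 fusion CH, C6 ester carbon, C7, C8 (carrying the methylidene C14), C9 and C10 diol carbons (C10 bonded to C1). The five-membered ring is C1–C5; the seven-membered ring is C1, C5–C10.
2. Retrosynthetic cuts, in order: C8=C14 (methylenation), the C9 and C10 hydroxyls (dihydroxylation), C9=C10 (ring-closing metathesis), the C6 ester, C4–isopropyl, then C5–C6 and C1–CH3 together.
3. Enabling feature: the quaternary C1 lies β and the fusion carbon C5 α to the carbinol carbon C4, and C5 carries the carbinol C6. This is the imprint of methyl conjugate addition to a C4 cyclopentenone followed by aldol of the C4–C5 enolate.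
4. Forward: the five-membered ring is present from the start (enone 6). Enone 6, Me3Al and aldehyde 9 are joined in one flask to give 13; isopropenyl addition, acylation and unmasking of C9 and C10 as vinyl groups follow. The seven-membered ring closes last, by metathesis, and is then dihydroxylated and methylenated.
5. Stereochemistry: C1 from the chiral copper–phosphoramidite catalyst; C5 from aldehyde approach anti to the C1 acetal group; C6 from the closed aldol transition state of the ring E-enolate; C4 from addition anti to the C5 side chain; C9 and C10 from osmylation anti to the angular methyl.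

Key step: step 5

Assumption: the phosphoramidite antipode for step 5 is chosen as the one that gives the (S)-configured C1; the sense of induction is to be established on the first run.

**Route**

Step 1
Reactants: 1 3-ethoxycyclopent-2-en-1-one; 2 1,3-dithiane
Product: 5 3-(1,3-dithian-2-yl)cyclopent-2-en-1-one, via 2-lithio-1,3-dithiane 3 (not isolated), via lithium alkoxide 1,2-adduct 4 (not isolated)
Conditions: 2, n-BuLi, THF, –30 °C; 1, –78 → 0 °C; 2 M aq. HCl, rt
Reagents that add atoms: water, O
Why: Stork–Danheiser alkylative carbonyl transposition, in which the lithiated dithiane adds 1,2 to the vinylogous ester and aqueous acid collapses the tertiary allylic alkoxide with loss of ethanol to the 3-substituted enone, the dithiane being stable to dilute acid.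

Step 2
Reactants: 5 3-(1,3-dithian-2-yl)cyclopent-2-en-1-one
Product: 6 3-(dimethoxymethyl)cyclopent-2-en-1-one
Conditions: PhI(OCOCF3)2, anhydrous MeOH, 0 °C → rt
Reagents that add atoms: methanol, CO
Why: Oxidative dethioacetalisation with a hypervalent iodine reagent activates sulfur as a leaving group and methanol displaces it twice, so the dimethyl acetal should form directly without freeing the sensitive formyl enone.

Step 3
Reactants: 7 ethyl 4-(benzyloxy)-3-oxobutanoate
Product: 8 ethyl 2-[2-(benzyloxymethyl)-1,3-dioxolan-2-yl]acetate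
Conditions: HOCH2CH2OH, TsOH·H2O (cat.), toluene, reflux, Dean–Stark
Reagents that add atoms: ethane-1,2-diol, OCCO
Why: Acid-catalysed ketalisation of a β-keto ester with azeotropic removal of water is standard and also blocks enolisation and β-elimination in the later aldehyde.

Step 4
Reactants: 8 ethyl 2-[2-(benzyloxymethyl)-1,3-dioxolan-2-yl]acetate
Product: 9 2-[2-(benzyloxymethyl)-1,3-dioxolan-2-yl]acetaldehyde
Conditions: DIBAL-H (1.1 equiv), CH2Cl2, –78 °C; MeOH, aq. Rochelle salt
Reagents that add atoms: none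
Why: Partial ester reduction with DIBAL-H at low temperature stops at the aldehyde because the tetrahedral aluminium hemiacetal, held by chelation to a ketal oxygen, survives until work-up.

Step 5
Reactants: 6 3-(dimethoxymethyl)cyclopent-2-en-1-one; 10 trimethylaluminium; 9 2-[2-(benzyloxymethyl)-1,3-dioxolan-2-yl]acetaldehyde
Product: 13 (2S,3S)-2-{(1S)-2-[2-(benzyloxymethyl)-1,3-dioxolan-2-yl]-1-hydroxyethyl}-3-(dimethoxymethyl)-3-methylcyclopentan-1-one, via dimethylaluminium enolate 11 (not isolated), via lithium aluminate enolate 12 (not isolated)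
Conditions: copper thiophene-2-carboxylate Cu(O2C-C4H3S) (2 mol%), O,O'-(1,1'-binaphthalene-2,2'-diyl) N,N-bis(1-phenylethyl)phosphoramidite (4 mol%, diastereomer with the axis and both stereocentres of like configuration, enantiomer as required for (S)-11), 10 (1.1 equiv), Et2O, –30 °C; MeLi (1.1 equiv), THF, –78 °C; 9 (1.5 equiv), –78 °C; H2O, aq. Rochelle salt
Reagents that add atoms: none
Why: A chiral monovalent copper–phosphoramidite complex, methylated by Me3Al, binds the enone, transfers methyl to the β-carbon C1 through a trivalent copper intermediate and releases the regiodefined aluminium enolate 11, which MeLi converts into the more nucleophilic aluminate 12; this adds to aldehyde 9 through a closed six-membered (Zimmerman–Traxler) transition state to form C5–C6. The closest known reaction type is the copper-catalysed asymmetric conjugate addition of trialkylaluminium reagents to 3-substituted cycloalkenones with trapping of the aluminium enolate after activation by an alkyllithium. No ring closes. C1 is set by the ligand; C5 by approach of the aldehyde to the enolate face anti to the branched dimethoxymethyl group on C1, hence cis to the methyl; C6 by the chair transition state of the ring-locked E-enolate with the aldehyde substituent equatorial, which gives the anti aldol. The step needs 1,4- rather than 1,2-methyl transfer, which copper catalysis in ether secures, and aldol addition rather than methyl transfer to the aldehyde or its β-elimination, which the near-stoichiometric Me3Al charge and the ketal-blocked β-carbon of 9 secure.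

Step 6
Reactants: 13 (2S,3S)-2-{(1S)-2-[2-(benzyloxymethyl)-1,3-dioxolan-2-yl]-1-hydroxyethyl}-3-(dimethoxymethyl)-3-methylcyclopentan-1-one
Product: 14 (1S,2S,3S)-2-{(1S)-2-[2-(benzyloxymethyl)-1,3-dioxolan-2-yl]-1-hydroxyethyl}-3-(dimethoxymethyl)-3-methyl-1-(prop-1-en-2-yl)cyclopentan-1-ol
Conditions: isopropenylmagnesium bromide, anhydrous CeCl3 (3 equiv each), THF, –78 °C; H2O
Reagents that add atoms: isopropenylmagnesium bromide, CC(=C)[Mg]Br
Why: Organocerium 1,2-addition suppresses enolisation and retro-aldol of the β-hydroxy ketone, and the nucleophile should enter the C4 carbonyl from the ring face opposite the C5 side chain, placing the new hydroxyl cis to that chain and to the C1 methyl.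

Step 7
Reactants: 14 (1S,2S,3S)-2-{(1S)-2-[2-(benzyloxymethyl)-1,3-dioxolan-2-yl]-1-hydroxyethyl}-3-(dimethoxymethyl)-3-methyl-1-(prop-1-en-2-yl)cyclopentan-1-ol
Product: 15 (1S)-2-[2-(benzyloxymethyl)-1,3-dioxolan-2-yl]-1-[(1S,2S,5S)-2-(dimethoxymethyl)-5-hydroxy-2-methyl-5-(prop-1-en-2-yl)cyclopentyl]ethyl 3-methylbutanoate
Conditions: isovaleryl chloride, pyridine, DMAP (cat.), CH2Cl2, 0 °C → rt
Reagents that add atoms: 3-methylbutanoyl chloride (isovaleryl chloride), CC(C)CC(Cl)=O
Why: DMAP-catalysed acylation distinguishes the secondary C6 hydroxyl from the tertiary allylic C4 hydroxyl on steric grounds, and the basic medium leaves both acetals intact.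

Step 8
Reactants: 15 (1S)-2-[2-(benzyloxymethyl)-1,3-dioxolan-2-yl]-1-[(1S,2S,5S)-2-(dimethoxymethyl)-5-hydroxy-2-methyl-5-(prop-1-en-2-yl)cyclopentyl]ethyl 3-methylbutanoate
Product: 16 (1S)-2-[2-(hydroxymethyl)-1,3-dioxolan-2-yl]-1-[(1S,2S,5R)-2-(dimethoxymethyl)-5-hydroxy-2-methyl-5-(propan-2-yl)cyclopentyl]ethyl 3-methylbutanoate
Conditions: H2 (1 atm), 10% Pd on carbon, EtOAc, rt
Reagents that add atoms: none
Why: Heterogeneous hydrogenation saturates the 1,1-disubstituted alkene and hydrogenolyses the benzyl ether in one operation without touching a stereocentre, the ester and acetals being inert in neutral ethyl acetate.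

Step 9
Reactants: 16 (1S)-2-[2-(hydroxymethyl)-1,3-dioxolan-2-yl]-1-[(1S,2S,5R)-2-(dimethoxymethyl)-5-hydroxy-2-methyl-5-(propan-2-yl)cyclopentyl]ethyl 3-methylbutanoate
Product: 17 (1S)-2-(2-formyl-1,3-dioxolan-2-yl)-1-[(1S,2S,5R)-2-(dimethoxymethyl)-5-hydroxy-2-methyl-5-(propan-2-yl)cyclopentyl]ethyl 3-methylbutanoate
Conditions: Dess–Martin periodinane, NaHCO3, CH2Cl2, rt
Reagents that add atoms: none
Why: Dess–Martin oxidation converts the primary alcohol to the aldehyde under buffered conditions without over-oxidation; the tertiary alcohol cannot react and the new aldehyde has no α-hydrogen.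

Step 10
Reactants: 17 (1S)-2-(2-formyl-1,3-dioxolan-2-yl)-1-[(1S,2S,5R)-2-(dimethoxymethyl)-5-hydroxy-2-methyl-5-(propan-2-yl)cyclopentyl]ethyl 3-methylbutanoate
Product: 18 (1S)-2-(2-formyl-1,3-dioxolan-2-yl)-1-[(1S,2S,5R)-2-formyl-5-hydroxy-2-methyl-5-(propan-2-yl)cyclopentyl]ethyl 3-methylbutanoate
Conditions: TsOH·H2O (cat.), THF/H2O 4:1, rt
Reagents that add atoms: water, O
Why: Acid-catalysed acetal hydrolysis should be chemoselective because the acyclic dimethyl acetal ionises readily, whereas the dioxolane flanked by the electron-withdrawing formyl group would give a strongly destabilised oxocarbenium ion.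

Step 11
Reactants: 18 (1S)-2-(2-formyl-1,3-dioxolan-2-yl)-1-[(1S,2S,5R)-2-formyl-5-hydroxy-2-methyl-5-(propan-2-yl)cyclopentyl]ethyl 3-methylbutanoate
Product: 19 (1S)-2-(2-ethenyl-1,3-dioxolan-2-yl)-1-[(1S,2R,5R)-2-ethenyl-5-hydroxy-2-methyl-5-(propan-2-yl)cyclopentyl]ethyl 3-methylbutanoate
Conditions: Ph3PCH3Br, KHMDS (excess), THF, 0 °C; 18, –78 → 0 °C
Reagents that add atoms: methyltriphenylphosphonium bromide, C[P+](c1ccccc1)(c1ccccc1)c1ccccc1.[Br-]
Why: Double Wittig methylenation is safe here because both aldehydes sit on fully substituted carbons and cannot enolise or eliminate, and aldehydes react with the ylide far faster than the hindered ester.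

Step 12
Reactants: 19 (1S)-2-(2-ethenyl-1,3-dioxolan-2-yl)-1-[(1S,2R,5R)-2-ethenyl-5-hydroxy-2-methyl-5-(propan-2-yl)cyclopentyl]ethyl 3-methylbutanoate
Product: 20 (3'R,3a'S,4'S,8a'R)-3'-hydroxy-8a'-methyl-3'-(propan-2-yl)-2',3',3a',4',5',8a'-hexahydro-1'H-spiro[1,3-dioxolane-2,6'-azulen]-4'-yl 3-methylbutanoate (trans-fused bicycle, C8 ethylene ketal, C9=C10 alkene)
Conditions: second-generation Grubbs catalyst RuCl2(=CHPh)(PCy3)(H2IMes) (10 mol%), toluene (2 mM), 80 °C
Reagents that add atoms: none
Why: Ring-closing metathesis joins the two vinyl termini into the seven-membered ring with loss of ethene; the trans, pseudo-diequatorial arms on the cyclopentane allow the trans-fused cycloheptene, and the ruthenium carbene tolerates ester, ketal and free tertiary alcohol.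

Step 13
Reactants: 20 spiro ketal cycloheptene described in step 12
Product: 21 (3R,3aS,4S,8aR)-3-hydroxy-8a-methyl-6-oxo-3-(propan-2-yl)-1,2,3,3a,4,5,6,8a-octahydroazulen-4-yl 3-methylbutanoate
Conditions: 1 M aq. HCl, THF, rt
Reagents that add atoms: water, O
Why: Hydrolysis of an allylic ketal is fast under mild acid because the oxocarbenium ion is conjugated with the alkene, giving the cycloheptenone without affecting the ester or the tertiary alcohol.

Step 14
Reactants: 21 (3R,3aS,4S,8aR)-3-hydroxy-8a-methyl-6-oxo-3-(propan-2-yl)-1,2,3,3a,4,5,6,8a-octahydroazulen-4-yl 3-methylbutanoate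
Product: 22 (3R,3aS,4S,7S,8S,8aS)-3,7,8-trihydroxy-8a-methyl-6-oxo-3-(propan-2-yl)decahydroazulen-4-yl 3-methylbutanoate
Conditions: OsO4 (5 mol%), NMO, citric acid, t-BuOH/H2O, rt
Reagents that add atoms: N-methylmorpholine N-oxide, C[N+]1([O-])CCOCC1; water, O
Why: Upjohn dihydroxylation adds both oxygens syn, and the axial angular methyl on C1 next to C10 blocks its face, so osmylation should occur on the opposite face and set C9 and C10 with the hydroxyls cis to each other and anti to the methyl, while the citric acid buffer keeps the β-acyloxy ketone from eliminating.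

Step 15
Reactants: 22 (3R,3aS,4S,7S,8S,8aS)-3,7,8-trihydroxy-8a-methyl-6-oxo-3-(propan-2-yl)decahydroazulen-4-yl 3-methylbutanoate
Product: 23 (3R,3aS,4S,7R,8S,8aS)-3,7,8-trihydroxy-8a-methyl-6-methylidene-3-(propan-2-yl)decahydroazulen-4-yl 3-methylbutanoate
Conditions: Zn, CH2Br2, TiCl4 (excess reagent), THF/CH2Cl2, 0 °C → rt
Reagents that add atoms: dibromomethane, BrCBr
Why: Takai–Lombardo methylenation uses a non-basic gem-dimetallic methylene reagent that olefinates hindered, enolisable and hydroxylated ketones without epimerising the α-carbinol C9 or eliminating the β-acyloxy group, and it leaves esters alone.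

**Compound list**

1 | 3-ethoxycyclopent-2-en-1-one | CCOC1=CC(=O)CC1 | starting material
2 | 1,3-dithiane | C1CSCSC1 | starting material
3 | 2-lithio-1,3-dithiane | [Li]C1SCCCS1 | intermediate (not isolated)
4 | lithium 1-(1,3-dithian-2-yl)-3-ethoxycyclopent-2-en-1-olate (racemic) | CCOC1=CC(O[Li])(CC1)C1SCCCS1 | intermediate (not isolated)
5 | 3-(1,3-dithian-2-yl)cyclopent-2-en-1-one | O=C1C=C(CC1)C1SCCCS1 | intermediate
6 | 3-(dimethoxymethyl)cyclopent-2-en-1-one | COC(OC)C1=CC(=O)CC1 | intermediate
7 | ethyl 4-(benzyloxy)-3-oxobutanoate | CCOC(=O)CC(=O)COCc1ccccc1 | starting material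
8 | ethyl 2-[2-(benzyloxymethyl)-1,3-dioxolan-2-yl]acetate | CCOC(=O)CC1(COCc2ccccc2)OCCO1 | intermediate
9 | 2-[2-(benzyloxymethyl)-1,3-dioxolan-2-yl]acetaldehyde | O=CCC1(COCc2ccccc2)OCCO1 | intermediate
10 | trimethylaluminium | C[Al](C)C | starting material
11 | dimethylaluminium (S)-3-(dimethoxymethyl)-3-methylcyclopent-1-en-1-olate | COC(OC)[C@@]1(C)CCC(O[Al](C)C)=C1 | intermediate (not isolated)
12 | lithium trimethyl[(S)-3-(dimethoxymethyl)-3-methylcyclopent-1-en-1-olato]aluminate | COC(OC)[C@@]1(C)CCC(O[Al-](C)(C)C)=C1.[Li+] | intermediate (not isolated)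
13 | (2S,3S)-2-{(1S)-2-[2-(benzyloxymethyl)-1,3-dioxolan-2-yl]-1-hydroxyethyl}-3-(dimethoxymethyl)-3-methylcyclopentan-1-one | C(OCc1ccccc1)C2(OCCO2)C[C@H](O)[C@@H]3[C@](C)(CCC3=O)C(OC)OC | intermediate
14 | (1S,2S,3S)-2-{(1S)-2-[2-(benzyloxymethyl)-1,3-dioxolan-2-yl]-1-hydroxyethyl}-3-(dimethoxymethyl)-3-methyl-1-(prop-1-en-2-yl)cyclopentan-1-ol | C(OCc1ccccc1)C2(OCCO2)C[C@H](O)[C@@H]3[C@](C)(CC[C@@]3(O)C(C)=C)C(OC)OC | intermediate
15 | (1S)-2-[2-(benzyloxymethyl)-1,3-dioxolan-2-yl]-1-[(1S,2S,5S)-2-(dimethoxymethyl)-5-hydroxy-2-methyl-5-(prop-1-en-2-yl)cyclopentyl]ethyl 3-methylbutanoate | C(OCc1ccccc1)C2(OCCO2)C[C@H](OC(=O)CC(C)C)[C@@H]3[C@](C)(CC[C@@]3(O)C(C)=C)C(OC)OC | intermediate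
16 | (1S)-2-[2-(hydroxymethyl)-1,3-dioxolan-2-yl]-1-[(1S,2S,5R)-2-(dimethoxymethyl)-5-hydroxy-2-methyl-5-(propan-2-yl)cyclopentyl]ethyl 3-methylbutanoate | OCC2(OCCO2)C[C@H](OC(=O)CC(C)C)[C@@H]3[C@](C)(CC[C@@]3(O)C(C)C)C(OC)OC | intermediate
17 | (1S)-2-(2-formyl-1,3-dioxolan-2-yl)-1-[(1S,2S,5R)-2-(dimethoxymethyl)-5-hydroxy-2-methyl-5-(propan-2-yl)cyclopentyl]ethyl 3-methylbutanoate | O=CC2(OCCO2)C[C@H](OC(=O)CC(C)C)[C@@H]3[C@](C)(CC[C@@]3(O)C(C)C)C(OC)OC | intermediate
18 | (1S)-2-(2-formyl-1,3-dioxolan-2-yl)-1-[(1S,2S,5R)-2-formyl-5-hydroxy-2-methyl-5-(propan-2-yl)cyclopentyl]ethyl 3-methylbutanoate | O=CC2(OCCO2)C[C@H](OC(=O)CC(C)C)[C@@H]3[C@](C)(CC[C@@]3(O)C(C)C)C=O | intermediate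
19 | (1S)-2-(2-ethenyl-1,3-dioxolan-2-yl)-1-[(1S,2R,5R)-2-ethenyl-5-hydroxy-2-methyl-5-(propan-2-yl)cyclopentyl]ethyl 3-methylbutanoate | C=CC2(OCCO2)C[C@H](OC(=O)CC(C)C)[C@@H]3[C@](C)(CC[C@@]3(O)C(C)C)C=C | intermediate
20 | (3'R,3a'S,4'S,8a'R)-3'-hydroxy-8a'-methyl-3'-(propan-2-yl)-2',3',3a',4',5',8a'-hexahydro-1'H-spiro[1,3-dioxolane-2,6'-azulen]-4'-yl 3-methylbutanoate | O1CCOC12C[C@H](OC(=O)CC(C)C)[C@@H]3[C@](C)(CC[C@@]3(O)C(C)C)C=C2 | intermediate
21 | (3R,3aS,4S,8aR)-3-hydroxy-8a-methyl-6-oxo-3-(propan-2-yl)-1,2,3,3a,4,5,6,8a-octahydroazulen-4-yl 3-methylbutanoate | O=C1C[C@H](OC(=O)CC(C)C)[C@@H]2[C@](C)(CC[C@@]2(O)C(C)C)C=C1 | intermediate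
22 | (3R,3aS,4S,7S,8S,8aS)-3,7,8-trihydroxy-8a-methyl-6-oxo-3-(propan-2-yl)decahydroazulen-4-yl 3-methylbutanoate | O=C1C[C@H](OC(=O)CC(C)C)[C@@H]2[C@](C)(CC[C@@]2(O)C(C)C)[C@H](O)[C@@H]1O | intermediate
23 | (3R,3aS,4S,7R,8S,8aS)-3,7,8-trihydroxy-8a-methyl-6-methylidene-3-(propan-2-yl)decahydroazulen-4-yl 3-methylbutanoate (CNP0204264.1) | C=C1C[C@H](OC(=O)CC(C)C)[C@@H]2[C@](C)(CC[C@@]2(O)C(C)C)[C@H](O)[C@@H]1O | target

**Step count**

Total steps: 15. Longest linear sequence: 13 steps (1 → 2 → 5 → 6 … → 15; the aldehyde branch 3 → 4 → 5 … → 15 is equally long).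

**Steps most likely to fail, with fallbacks**

Step 5. The aluminium-bound enolate may add sluggishly to the aldehyde, residual methylaluminium species may consume the aldehyde by methyl transfer, and the one-pot aldol may show poor facial or anti/syn control. Fallback: separate the two bond formations. Starting from enone 6, the same copper-catalysed methyl addition is run and the aluminium enolate 11 is acetylated in the flask with acetic anhydride to give (S)-3-(dimethoxymethyl)-3-methylcyclopent-1-en-1-yl acetate F1, which is isolated. Two equivalents of MeLi in THF at 0 °C cleave the enol acetate to the aluminium-free lithium (S)-3-(dimethoxymethyl)-3-methylcyclopent-1-en-1-olate F2. At –78 °C this enolate, as such or after transmetalation with ZnCl2, adds to aldehyde 9 and the route is rejoined at 13.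

Step 15. The free C9 and C10 hydroxyls may sequester the zinc–titanium reagent, or the α-ketol may isomerise under Lewis acid, so that methylenation stalls. Fallback: mask the diol and use a titanium alkylidene. From 22, 2,2-dimethoxypropane and PPTS give the C9,C10 acetonide of 22 F3. The Tebbe reagent Cp2Ti(μ-CH2)(μ-Cl)AlMe2 in THF/toluene at –40 → 0 °C is non-basic and methylenates ketones faster than esters, and should give the C9,C10 acetonide of the target F4. Aqueous acetic acid at rt removes the acetonide and returns to 23.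

Step 12. Both vinyl groups sit on fully substituted carbons, so initiation may be slow and catalyst decay or intermolecular metathesis may outrun ring closure. Fallback: close the ring by reductive carbonyl coupling instead, bypassing steps 11 and 12. Dialdehyde 18 is added slowly at high dilution to low-valent titanium (TiCl3(DME)1.5, Zn–Cu couple, DME, reflux); aldehydes couple much faster than the ester, and this McMurry coupling should give cycloalkene 20 directly, where the route is rejoined. No new compound arises (entry F0).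

**Further compounds**

F1 | step 5 | (S)-3-(dimethoxymethyl)-3-methylcyclopent-1-en-1-yl acetate | COC(OC)[C@@]1(C)CCC(OC(C)=O)=C1
F2 | step 5 | lithium (S)-3-(dimethoxymethyl)-3-methylcyclopent-1-en-1-olate | COC(OC)[C@@]1(C)CCC(O[Li])=C1
F3 | step 15 | C9,C10 acetonide of 22 | O=C1C[C@H](OC(=O)CC(C)C)[C@@H]2[C@](C)(CC[C@@]2(O)C(C)C)[C@H]3[C@@H]1OC(C)(C)O3
F4 | step 15 | C9,C10 acetonide of 23 | C=C1C[C@H](OC(=O)CC(C)C)[C@@H]2[C@](C)(CC[C@@]2(O)C(C)C)[C@H]3[C@@H]1OC(C)(C)O3
F0 | step 12 | none | none
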